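**Retrosynthetic overview**
1. The strategy rests on the benzo ring C4a–C5–C6–C7–C8–C8a of the 4-phenylchroman-2-one. It carries oxygen on C5, C7 and C8a (1,3,5), only O1 on C8a is acylated (lactone O1–C2), the C4-bearing chain sits on C4a and the 3-arylpropanoyl group on C8. The ring is built de novo so that each oxygen arrives already differentiated.
2. Key disconnection: benzannulation of 3-ethoxy-4-alkylcyclobutenone 6 with siloxyalkyne 14 forms C8a–C8, C7–C6 and C8a–C4a. The phenol freed on C8a then closes O1–C2 on the pendant methyl ester in the same flask.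
3. Cyclobutenone 6 comes from the ketene [2+2] of acid chloride 3 with ethoxyacetylene. The C4 stereocentre is set by desymmetrising methanolysis of 3-phenylglutaric anhydride.
4. Siloxyalkyne 14 comes from ynolate homologation and O-silylation of the dioxolane of an α-keto ester, itself made from an arylethyl Grignard reagent and diethyl oxalate.
5. Ring order: cyclobutenone (transient), then the carbocyclic aromatic ring, then the lactone; the end game is desilylation, ketal hydrolysis and ether cleavage.

Key step: step 7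

Assumption: of the pseudoenantiomeric quinine- and quinidine-derived thiourea catalysts, the one that opens anhydride 1 to the (R)-hemiester 2 is used; the sense is to be checked on 2 by its sign of rotation before material is carried on.
Remark: anhydride 1 is taken as commercial (otherwise one step from 3-phenylglutaric acid with acetic anhydride). The distal phenol is carried as a methyl ether and the C5 oxygen as the ethyl ether that ethoxyacetylene delivers.

**Route**

Step 1
Reactants: 1 3-phenylglutaric anhydride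
Product: 2 (3R)-5-methoxy-5-oxo-3-phenylpentanoic acid
Conditions: MeOH (10 equiv), 9-amino-9-deoxy-epi-cinchona 3,5-bis(trifluoromethyl)phenylthiourea (10 mol %), MTBE, rt
Reagents that add atoms: methanol, CO
Why: Desymmetrising alcoholysis of a prochiral cyclic anhydride under bifunctional cinchona thiourea catalysis, in which the quinuclidine activates methanol and the thiourea binds one of the two enantiotopic carbonyl groups, so the stereocentre (later C4) is set by catalyst control; the hemiester can be enriched further by crystallisation of an amine salt.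

Step 2
Reactants: 2 (3R)-5-methoxy-5-oxo-3-phenylpentanoic acid
Product: 3 methyl (3S)-5-chloro-5-oxo-3-phenylpentanoate
Conditions: (COCl)2, DMF (cat.), CH2Cl2, 0 °C → rt
Reagents that add atoms: oxalyl chloride, O=C(Cl)C(=O)Cl
Why: Vilsmeier-type activation converts the free acid into the acid chloride without touching the methyl ester, and the stereocentre, β to both carbonyl groups, cannot epimerise (the descriptor changes only through the priority rules).

Step 3
Reactants: 3 methyl (3S)-5-chloro-5-oxo-3-phenylpentanoate; 4 ethoxyacetylene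
Product: 6 methyl (3S)-3-(2-ethoxy-4-oxocyclobut-2-en-1-yl)-3-phenylpropanoate (both epimers at ring C1), via ketene 5 (not isolated)
Conditions: Et3N (1.3 equiv), 4 (3 equiv), CH2Cl2, slow addition of 3, 0 °C → rt
Reagents that add atoms: none
Why: Dehydrochlorination gives aldoketene 5, which the ynol ether traps in a regioselective ketene–alkoxyacetylene [2+2] (the alkyne CH carbon attacks the ketene carbonyl carbon) to give the 3-ethoxy-4-alkylcyclobutenone; slow addition into excess 4 holds ketene dimerisation back, and the uncontrolled ring stereocentre is irrelevant because that carbon becomes aromatic.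

Step 4
Reactants: 7 1-(2-bromoethyl)-4-methoxybenzene; 8 diethyl oxalate
Product: 10 ethyl 4-(4-methoxyphenyl)-2-oxobutanoate, via Grignard reagent 9 (not isolated)
Conditions: Mg, THF, rt; then added to 8 (2.5 equiv), THF, −78 °C; aq HCl
Reagents that add atoms: none
Why: Mono-addition of a Grignard reagent to an oxalate diester, which stops at the α-keto ester because the magnesium hemiketal alkoxide survives at low temperature until work-up.

Step 5
Reactants: 10 ethyl 4-(4-methoxyphenyl)-2-oxobutanoate
Product: 11 ethyl 2-[2-(4-methoxyphenyl)ethyl]-1,3-dioxolane-2-carboxylate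
Conditions: TMSOCH2CH2OTMS, TMSOTf (cat.), CH2Cl2, −78 °C → rt
Reagents that add atoms: 1,2-bis(trimethylsilyloxy)ethane, C[Si](C)(C)OCCO[Si](C)(C)C
Why: Aprotic ketalisation under Noyori conditions converts the electrophilic α-keto carbonyl into the dioxolane, driven by formation of hexamethyldisiloxane and free of the transesterification that free glycol and acid could cause.

Step 6
Reactants: 11 ethyl 2-[2-(4-methoxyphenyl)ethyl]-1,3-dioxolane-2-carboxylate
Product: 14 2-[2-(4-methoxyphenyl)ethyl]-2-{[tri(propan-2-yl)silyl]oxyethynyl}-1,3-dioxolane, via dibromoenolate 12 (not isolated), via lithium ynolate 13 (not isolated)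
Conditions: CH2Br2, LiTMP (2.2 equiv), THF, −78 °C; n-BuLi, −78 °C → rt; TIPSCl, 0 °C → rt
Reagents that add atoms: dibromomethane, BrCBr; triisopropylsilyl chloride, CC(C)[Si](Cl)(C(C)C)C(C)C
Why: Kowalski ynolate formation, in which LiCHBr2 adds to the ester, enolate 12 undergoes bromine–lithium exchange and the carbenoid rearranges by 1,2-shift of the dioxolanyl carbon to ynolate 13, which the bulky silyl chloride traps on oxygen.

Step 7
Reactants: 6 methyl (3S)-3-(2-ethoxy-4-oxocyclobut-2-en-1-yl)-3-phenylpropanoate; 14 2-[2-(4-methoxyphenyl)ethyl]-2-{[tri(propan-2-yl)silyl]oxyethynyl}-1,3-dioxolane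
Product: 20 (4R)-5-ethoxy-8-{2-[2-(4-methoxyphenyl)ethyl]-1,3-dioxolan-2-yl}-4-phenyl-7-(triisopropylsilyloxy)-3,4-dihydro-2H-chromen-2-one, via vinylketene 15 (not isolated), via siloxycyclobutenone 16 (not isolated), via dienylketene 17 (not isolated), via cyclohexadienone 18 (not isolated), via phenol ester 19 (not isolated)
Conditions: 14 (1.5 equiv), toluene (0.3 M), 80 → 110 °C; then PPTS (5 mol %), 80 °C, to complete lactonisation
Reagents that add atoms: none
Why: Heating opens 6 by 4π electrocyclic reversion to the ethoxy vinylketene 15, whose ketene C=C adds 14 in a polarity-matched [2+2] (the ketal-bearing alkyne carbon attacks the ketene carbonyl carbon to form C8a–C8 and the siloxy-bearing carbon joins the ketene α-carbon to form C7–C6) to give 16; a second 4π opening gives dienylketene 17, 6π electrocyclisation forms C8a–C4a (18) and enolisation gives phenol 19. This is the Danheiser benzannulation of a cyclobutenone with a siloxyalkyne, applied here to a vinylogous-ester cyclobutenone and to an alkyne carrying a ketal carbon, both more demanding members of the class. The carbocyclic aromatic ring is thus closed by thermal disrotatory 6π electrocyclisation and the lactone ring by 6-exo-trig acyl substitution of the C8a hydroxyl, the only free hydroxyl, on the methyl ester, a closure favoured by the buttressing C5 ethoxy and C4 phenyl groups and finished by a trace of acid that leaves the aryl silyl ether intact. No stereocentre is created: the ring carbon of 6 becomes aromatic C4a, and C4, which is not α to a carbonyl, is a spectator under neutral thermal conditions. The selectivity needed is regiochemical (oxygen on C5, C7 and C8a, carbon on C4a and C8, hydrogen on C6) and is fixed by the polarisation of ketene and ynol ether together with the positions of the substituents on the two partners. An excess of 14 keeps the hindered phenol from being acylated by unreacted 15.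

Step 8
Reactants: 20 (4R)-5-ethoxy-8-{2-[2-(4-methoxyphenyl)ethyl]-1,3-dioxolan-2-yl}-4-phenyl-7-(triisopropylsilyloxy)-3,4-dihydro-2H-chromen-2-one
Product: 22 (4R)-5-ethoxy-7-hydroxy-8-[3-(4-methoxyphenyl)propanoyl]-4-phenyl-3,4-dihydro-2H-chromen-2-one, via phenol ketal 21 (not isolated)
Conditions: TBAF, AcOH, THF, 0 °C; then 2 M aq HCl, rt
Reagents that add atoms: water, O
Why: Buffered fluoride cleaves the aryl silyl ether without opening the aryl lactone, and dilute aqueous acid then hydrolyses the dioxolane of the electron-rich, doubly ortho-substituted aryl ketone (carbonyl oxygen from water); the C5 oxygen is still an ether, so the lactone cannot migrate.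

Step 9
Reactants: 22 (4R)-5-ethoxy-7-hydroxy-8-[3-(4-methoxyphenyl)propanoyl]-4-phenyl-3,4-dihydro-2H-chromen-2-one
Product: 23 (4R)-5,7-dihydroxy-8-[3-(4-hydroxyphenyl)propanoyl]-4-phenyl-3,4-dihydro-2H-chromen-2-one
Conditions: BBr3 (6 equiv), CH2Cl2, −78 °C → rt; ice-water
Reagents that add atoms: none
Why: Boron tribromide ether cleavage removes the aryl ethyl and aryl methyl ethers by bromide attack on the O-alkyl carbon of the boron-complexed ethers, while the aryl lactone (no alkyl–oxygen bond), the chelated ketone and the C4 stereocentre should be untouched and cold aqueous work-up hydrolyses the aryl borates.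

**Compound list**
1 | 3-phenylglutaric anhydride (4-phenyloxane-2,6-dione) | O=C1CC(c2ccccc2)CC(=O)O1 | starting material
2 | (3R)-5-methoxy-5-oxo-3-phenylpentanoic acid | COC(=O)C[C@H](c1ccccc1)CC(=O)O | intermediate
3 | methyl (3S)-5-chloro-5-oxo-3-phenylpentanoate | COC(=O)C[C@H](c1ccccc1)CC(=O)Cl | intermediate
4 | ethoxyacetylene | CCOC#C | starting material
5 | methyl (3S)-5-oxo-3-phenylpent-4-enoate (ketene) | COC(=O)C[C@H](c1ccccc1)C=C=O | intermediate (not isolated)
6 | methyl (3S)-3-(2-ethoxy-4-oxocyclobut-2-en-1-yl)-3-phenylpropanoate, both epimers at ring C1 | COC(=O)C[C@H](c1ccccc1)C1C(=O)C=C1OCC | intermediate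
7 | 1-(2-bromoethyl)-4-methoxybenzene | COc1ccc(CCBr)cc1 | starting material
8 | diethyl oxalate | CCOC(=O)C(=O)OCC | starting material
9 | [2-(4-methoxyphenyl)ethyl]magnesium bromide | COc1ccc(CC[Mg]Br)cc1 | intermediate (not isolated)
10 | ethyl 4-(4-methoxyphenyl)-2-oxobutanoate | CCOC(=O)C(=O)CCc1ccc(OC)cc1 | intermediate
11 | ethyl 2-[2-(4-methoxyphenyl)ethyl]-1,3-dioxolane-2-carboxylate | CCOC(=O)C1(CCc2ccc(OC)cc2)OCCO1 | intermediate
12 | lithium 2,2-dibromo-1-{2-[2-(4-methoxyphenyl)ethyl]-1,3-dioxolan-2-yl}ethen-1-olate | [Li]OC(=C(Br)Br)C1(CCc2ccc(OC)cc2)OCCO1 | intermediate (not isolated)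
13 | lithium 2-{2-[2-(4-methoxyphenyl)ethyl]-1,3-dioxolan-2-yl}ethyn-1-olate | [Li]OC#CC1(CCc2ccc(OC)cc2)OCCO1 | intermediate (not isolated)
14 | 2-[2-(4-methoxyphenyl)ethyl]-2-{[tri(propan-2-yl)silyl]oxyethynyl}-1,3-dioxolane | CC(C)[Si](C(C)C)(C(C)C)OC#CC1(CCc2ccc(OC)cc2)OCCO1 | intermediate
15 | methyl (3S)-5-ethoxy-7-oxo-3-phenylhepta-4,6-dienoate (vinylketene, C4=C5 geometry open) | COC(=O)C[C@H](c1ccccc1)C=C(OCC)C=C=O | intermediate (not isolated)
16 | methyl (3S)-5-ethoxy-5-[3-{2-[2-(4-methoxyphenyl)ethyl]-1,3-dioxolan-2-yl}-4-oxo-2-(triisopropylsilyloxy)cyclobut-2-en-1-yl]-3-phenylpent-4-enoate | COC(=O)C[C@H](c1ccccc1)C=C(OCC)C1C(=O)C(C2(CCc3ccc(OC)cc3)OCCO2)=C1O[Si](C(C)C)(C(C)C)C(C)C | intermediate (not isolated)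
17 | methyl (3S)-5-ethoxy-8-{2-[2-(4-methoxyphenyl)ethyl]-1,3-dioxolan-2-yl}-9-oxo-3-phenyl-7-(triisopropylsilyloxy)nona-4,6,8-trienoate (dienylketene) | COC(=O)C[C@H](c1ccccc1)C=C(OCC)C=C(O[Si](C(C)C)(C(C)C)C(C)C)C(=C=O)C1(CCc2ccc(OC)cc2)OCCO1 | intermediate (not isolated)
18 | methyl (3S)-3-[2-ethoxy-5-{2-[2-(4-methoxyphenyl)ethyl]-1,3-dioxolan-2-yl}-6-oxo-4-(triisopropylsilyloxy)cyclohexa-2,4-dien-1-yl]-3-phenylpropanoate | COC(=O)C[C@H](c1ccccc1)C1C(=O)C(C2(CCc3ccc(OC)cc3)OCCO2)=C(O[Si](C(C)C)(C(C)C)C(C)C)C=C1OCC | intermediate (not isolated)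
19 | methyl (3R)-3-[6-ethoxy-2-hydroxy-3-{2-[2-(4-methoxyphenyl)ethyl]-1,3-dioxolan-2-yl}-4-(triisopropylsilyloxy)phenyl]-3-phenylpropanoate | COC(=O)C[C@H](c1ccccc1)c1c(OCC)cc(O[Si](C(C)C)(C(C)C)C(C)C)c(C2(CCc3ccc(OC)cc3)OCCO2)c1O | intermediate (not isolated)
20 | (4R)-5-ethoxy-8-{2-[2-(4-methoxyphenyl)ethyl]-1,3-dioxolan-2-yl}-4-phenyl-7-(triisopropylsilyloxy)-3,4-dihydro-2H-chromen-2-one | O=C1C[C@H](c2ccccc2)c2c(OCC)cc(O[Si](C(C)C)(C(C)C)C(C)C)c(C3(CCc4ccc(OC)cc4)OCCO3)c2O1 | intermediate
21 | (4R)-5-ethoxy-7-hydroxy-8-{2-[2-(4-methoxyphenyl)ethyl]-1,3-dioxolan-2-yl}-4-phenyl-3,4-dihydro-2H-chromen-2-one | O=C1C[C@H](c2ccccc2)c2c(OCC)cc(O)c(C3(CCc4ccc(OC)cc4)OCCO3)c2O1 | intermediate (not isolated)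
22 | (4R)-5-ethoxy-7-hydroxy-8-[3-(4-methoxyphenyl)propanoyl]-4-phenyl-3,4-dihydro-2H-chromen-2-one | O=C1C[C@H](c2ccccc2)c2c(OCC)cc(O)c(C(=O)CCc3ccc(OC)cc3)c2O1 | intermediate
23 | (4R)-5,7-dihydroxy-8-[3-(4-hydroxyphenyl)propanoyl]-4-phenyl-3,4-dihydro-2H-chromen-2-one | O=C1C[C@H](c2ccccc2)c2c(O)cc(O)c(C(=O)CCc3ccc(O)cc3)c2O1 | target

**Step count**
Total: 9 steps. Longest linear sequence: 6 steps (1, 2, 3, 7, 8, 9 from anhydride 1, or 4, 5, 6, 7, 8, 9 from bromide 7).

**Steps most likely to fail**

Step 7. The [2+2] capture of vinylketene 15 may be too slow, because the attacking alkyne carbon of 14 carries a fully substituted, inductively deactivating dioxolane carbon. In that case 15 may dimerise or suffer a [1,5]-hydrogen shift from C4–H (which removes the stereocentre in that material), or 14 may isomerise to a silylketene first. The fallback carries the C8 carbonyl at the alcohol oxidation level on a less hindered, more electron-rich alkyne. It sets out from keto ester 10. Reduction with NaBH4 (EtOH, 0 °C) gives ethyl 2-hydroxy-4-(4-methoxyphenyl)butanoate F1, and TBSCl with imidazole gives ethyl 2-(tert-butyldimethylsilyloxy)-4-(4-methoxyphenyl)butanoate F2. The ynolate sequence of step 6 then leads through the dibromoenolate F3 and the lithium ynolate F4 to the siloxyalkyne F5. Heating F5 with 6 in toluene should give, by way of 15, the cyclobutenone adduct F6, the dienylketene F7, the cyclohexadienone F8 and the phenol ester F9, the lactone F10. TBAF with AcOH removes both silyl groups to give the diol F11, and activated MnO2 (CH2Cl2, rt) oxidises the o-hydroxybenzylic alcohol to the ketone, which is compound 22, where the route is rejoined.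

Step 6. After bromine–lithium exchange the carbenoid may be protonated, or may lose a dioxolane alkoxide, instead of undergoing the 1,2-shift of the hindered oxygenated carbon; the ynolate may also silylate on carbon to give a silylketene. The fallback replaces ester homologation by oxidation of a terminal acetylide. It sets out from ketal ester 11. DIBAL-H (CH2Cl2, −78 °C) gives 2-[2-(4-methoxyphenyl)ethyl]-1,3-dioxolane-2-carbaldehyde F12, and the Ohira–Bestmann reagent (K2CO3, MeOH, rt) gives 2-ethynyl-2-[2-(4-methoxyphenyl)ethyl]-1,3-dioxolane F13. Deprotonation with n-BuLi (THF, −78 °C) gives the lithium acetylide F14, which lithium tert-butyl peroxide (from t-BuOOH and LiHMDS) oxidises to ynolate 13. O-Silylation with TIPSOTf at −78 °C then gives compound 14, where the route is rejoined.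

Step 3. Amine-promoted dimerisation or acylation of aldoketene 5 may outrun its cycloaddition with 4, and the ammonium chloride may add to the ynol ether. The fallback generates the ketene reductively and without amine. It sets out from acid chloride 3. α-Bromination of the Hell–Volhard–Zelinsky type (NBS, cat. HBr, SOCl2, 70 °C, in the dark; only the acid chloride enolises) gives methyl (3R)-4-bromo-5-chloro-5-oxo-3-phenylpentanoate F15 as a mixture of C4 epimers. Activated zinc (THF, −10 °C) in the presence of excess 4 effects 1,2-dehalogenation to ketene 5, which is intercepted by 4 to give compound 6, where the route is rejoined.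

**Further compounds**
F1 | step 7 | ethyl 2-hydroxy-4-(4-methoxyphenyl)butanoate (racemic) | CCOC(=O)C(O)CCc1ccc(OC)cc1
F2 | step 7 | ethyl 2-(tert-butyldimethylsilyloxy)-4-(4-methoxyphenyl)butanoate (racemic) | CCOC(=O)C(O[Si](C)(C)C(C)(C)C)CCc1ccc(OC)cc1
F3 | step 7 | lithium 1,1-dibromo-3-(tert-butyldimethylsilyloxy)-5-(4-methoxyphenyl)pent-1-en-2-olate | [Li]OC(=C(Br)Br)C(O[Si](C)(C)C(C)(C)C)CCc1ccc(OC)cc1
F4 | step 7 | lithium 3-(tert-butyldimethylsilyloxy)-5-(4-methoxyphenyl)pent-1-yn-1-olate | [Li]OC#CC(O[Si](C)(C)C(C)(C)C)CCc1ccc(OC)cc1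
F5 | step 7 | tert-butyl{[5-(4-methoxyphenyl)-1-(triisopropylsilyloxy)pent-1-yn-3-yl]oxy}dimethylsilane | CC(C)[Si](C(C)C)(C(C)C)OC#CC(O[Si](C)(C)C(C)(C)C)CCc1ccc(OC)cc1
F6 | step 7 | methyl (3S)-5-[3-{1-(tert-butyldimethylsilyloxy)-3-(4-methoxyphenyl)propyl}-4-oxo-2-(triisopropylsilyloxy)cyclobut-2-en-1-yl]-5-ethoxy-3-phenylpent-4-enoate | COC(=O)C[C@H](c1ccccc1)C=C(OCC)C1C(=O)C(C(O[Si](C)(C)C(C)(C)C)CCc2ccc(OC)cc2)=C1O[Si](C(C)C)(C(C)C)C(C)C
F7 | step 7 | methyl (3S)-8-[1-(tert-butyldimethylsilyloxy)-3-(4-methoxyphenyl)propyl]-5-ethoxy-9-oxo-3-phenyl-7-(triisopropylsilyloxy)nona-4,6,8-trienoate | COC(=O)C[C@H](c1ccccc1)C=C(OCC)C=C(O[Si](C(C)C)(C(C)C)C(C)C)C(=C=O)C(O[Si](C)(C)C(C)(C)C)CCc1ccc(OC)cc1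
F8 | step 7 | methyl (3S)-3-[5-{1-(tert-butyldimethylsilyloxy)-3-(4-methoxyphenyl)propyl}-2-ethoxy-6-oxo-4-(triisopropylsilyloxy)cyclohexa-2,4-dien-1-yl]-3-phenylpropanoate | COC(=O)C[C@H](c1ccccc1)C1C(=O)C(C(O[Si](C)(C)C(C)(C)C)CCc2ccc(OC)cc2)=C(O[Si](C(C)C)(C(C)C)C(C)C)C=C1OCC
F9 | step 7 | methyl (3R)-3-[3-{1-(tert-butyldimethylsilyloxy)-3-(4-methoxyphenyl)propyl}-6-ethoxy-2-hydroxy-4-(triisopropylsilyloxy)phenyl]-3-phenylpropanoate | COC(=O)C[C@H](c1ccccc1)c1c(OCC)cc(O[Si](C(C)C)(C(C)C)C(C)C)c(C(O[Si](C)(C)C(C)(C)C)CCc2ccc(OC)cc2)c1O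
F10 | step 7 | (4R)-8-[1-(tert-butyldimethylsilyloxy)-3-(4-methoxyphenyl)propyl]-5-ethoxy-4-phenyl-7-(triisopropylsilyloxy)-3,4-dihydro-2H-chromen-2-one (both carbinol epimers) | O=C1C[C@H](c2ccccc2)c2c(OCC)cc(O[Si](C(C)C)(C(C)C)C(C)C)c(C(O[Si](C)(C)C(C)(C)C)CCc3ccc(OC)cc3)c2O1
F11 | step 7 | (4R)-5-ethoxy-7-hydroxy-8-[1-hydroxy-3-(4-methoxyphenyl)propyl]-4-phenyl-3,4-dihydro-2H-chromen-2-one (both carbinol epimers) | O=C1C[C@H](c2ccccc2)c2c(OCC)cc(O)c(C(O)CCc3ccc(OC)cc3)c2O1
F12 | step 6 | 2-[2-(4-methoxyphenyl)ethyl]-1,3-dioxolane-2-carbaldehyde | O=CC1(CCc2ccc(OC)cc2)OCCO1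
F13 | step 6 | 2-ethynyl-2-[2-(4-methoxyphenyl)ethyl]-1,3-dioxolane | C#CC1(CCc2ccc(OC)cc2)OCCO1
F14 | step 6 | lithium {2-[2-(4-methoxyphenyl)ethyl]-1,3-dioxolan-2-yl}acetylide | [Li]C#CC1(CCc2ccc(OC)cc2)OCCO1
F15 | step 3 | methyl (3R)-4-bromo-5-chloro-5-oxo-3-phenylpentanoate (both C4 epimers) | COC(=O)C[C@H](c1ccccc1)C(Br)C(=O)Cl
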